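**Strategy.** Everything rests on taking ring B apart at C5'–C6', C1'–C2' and C2'–C3'. Ring B has 2'-OH para to 5'-OMe, with O-4' on the carbon next to that methoxy. This hydroquinone monomethyl ether pattern is what a chromium carbene benzannulation produces, each oxygen already distinct. In one operation the carbene carbon and alkoxyvinyl arm of a (1-tert-butoxyvinyl)(methoxy)carbene Cr(CO)5 complex, one CO ligand and the terminal alkyne of 2-ethynyl-5,6,7,8-tetramethoxychromone (rings A and C complete) are joined into the arene. The alkyne comes from 1,2,3,4-tetramethoxybenzene via an acetal-masked 2-formylchromone; acid finally frees 4'-OH.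

Key step: step 8

Assumption: ethyl diethoxyacetate, TMSCHN2 (hexane solution), 2,4-dihydroxy-5-methoxybenzaldehyde and 3-(triisopropylsilyl)propiolic acid are treated as purchasable reagents.

**Route**

Step 1
Reactants: 1 1,2,3,4-tetramethoxybenzene
Product: 3 2,3,4,5-tetramethoxybenzaldehyde, via iminium chloride 2 (not isolated)
Conditions: POCl3, DMF, 0 → 80 °C; then H2O, 50 °C
Reagents that add atoms: N,N-dimethylformamide, CN(C)C=O; water, O
Why: Vilsmeier–Haack formylation of the electron-rich arene can only reach one of the two symmetry-equivalent free positions (each para to a methoxy group), and the aryl iminium salt is hydrolysed to the aldehyde by warm water.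

Step 2
Reactants: 3 2,3,4,5-tetramethoxybenzaldehyde
Product: 5 2,3,4,5-tetramethoxyphenol, via aryl formate 4 (not isolated)
Conditions: mCPBA, CH2Cl2, 0 °C → rt; aq. NaHCO3 wash; then Et3N (cat.), MeOH, rt
Reagents that add atoms: meta-chloroperoxybenzoic acid, O=C(OO)c1cccc(Cl)c1
Why: Baeyer–Villiger (Dakin-type) oxidation, in which the electron-rich aryl group migrates in preference to hydrogen, should give the aryl formate, which is methanolysed to the phenol under mild amine catalysis.

Step 3
Reactants: 5 2,3,4,5-tetramethoxyphenol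
Product: 7 1-(2-hydroxy-3,4,5,6-tetramethoxyphenyl)ethan-1-one, via difluoroboron chelate 6 (not isolated)
Conditions: AcOH, BF3·OEt2, 90 °C; then H2O, 60 °C
Reagents that add atoms: acetic acid, CC(=O)O
Why: BF3-mediated Friedel–Crafts (Fries-type) C-acetylation should take the single open ring position, which lies ortho to the phenol, the product being held as a boron chelate between phenol and ketone that warm water hydrolyses.

Step 4
Reactants: 7 1-(2-hydroxy-3,4,5,6-tetramethoxyphenyl)ethan-1-one; 8 ethyl 2,2-diethoxyacetate
Product: 10 2-(diethoxymethyl)-5,6,7,8-tetramethoxy-4H-chromen-4-one, via diketone acetal 9 (not isolated)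
Conditions: NaH, THF, reflux; AcOH quench; then H2SO4 (cat.), EtOH, 70 °C
Reagents that add atoms: none
Why: Claisen condensation of the ketone enolate with the activated α,α-dialkoxy ester followed by acid cyclodehydration of the o-hydroxyaryl 1,3-diketone is the standard chromone construction, and ethanol as solvent keeps the diethyl acetal intact so that C-2 carries the aldehyde oxidation level from the start.

Step 5
Reactants: 10 2-(diethoxymethyl)-5,6,7,8-tetramethoxy-4H-chromen-4-one
Product: 11 5,6,7,8-tetramethoxy-4-oxo-4H-chromene-2-carbaldehyde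
Conditions: HCO2H/H2O (4:1), 60 °C; then toluene azeotrope
Reagents that add atoms: water, O
Why: Acid-catalysed acetal hydrolysis should unmask the aldehyde without touching the chromone or the aryl methyl ethers, and azeotropic drying returns the readily hydrated, electron-poor aldehyde to its carbonyl form just before use.

Step 6
Reactants: 11 5,6,7,8-tetramethoxy-4-oxo-4H-chromene-2-carbaldehyde
Product: 12 2-ethynyl-5,6,7,8-tetramethoxy-4H-chromen-4-one
Conditions: TMSCHN2, LiN(iPr)2, THF, −78 °C; then 11, −78 °C → rt
Reagents that add atoms: (trimethylsilyl)diazomethane, C[Si](C)(C)C=[N+]=[N-]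
Why: In this Colvin rearrangement the lithiated silyl diazomethane should add to the aldehyde (far more electrophilic than the vinylogous-ester C-4 carbonyl), Peterson elimination then gives a diazoalkene that loses N2, and a 1,2-hydrogen shift of the alkylidene carbene gives the terminal alkyne, all under aprotic conditions that spare C-2 of the chromone and the activated alkyne from the alkoxide addition expected in basic methanol.

Step 7
Reactants: 13 tert-butyl vinyl ether; 14 chromium hexacarbonyl, Cr(CO)6
Product: 17 pentacarbonyl[(1-tert-butoxyvinyl)(methoxy)carbene]chromium, via vinyllithium CH2=C(OtBu)Li 15 (not isolated), via acylchromate Li[(CO)5CrC(O)C(OtBu)=CH2] 16 (not isolated)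
Conditions: t-BuLi, THF, −78 → 0 °C; Cr(CO)6, THF, 0 °C → rt; solvent switch; MeOTf, CH2Cl2, 0 °C
Reagents that add atoms: methyl trifluoromethanesulfonate, COS(=O)(=O)C(F)(F)F
Why: Fischer carbene synthesis, in which α-lithiation of the alkyl vinyl ether, addition of the vinyllithium to a CO ligand and hard O-methylation of the acyl chromate follow one another, should give the complex, and MeOTf in CH2Cl2 avoids the aqueous acidic medium that would endanger the tert-butyl enol ether.

Step 8
Reactants: 12 2-ethynyl-5,6,7,8-tetramethoxy-4H-chromen-4-one; 17 pentacarbonyl[(1-tert-butoxyvinyl)(methoxy)carbene]chromium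
Product: 19 2-(4-tert-butoxy-2-hydroxy-5-methoxyphenyl)-5,6,7,8-tetramethoxy-4H-chromen-4-one, via arene complex (ArH)Cr(CO)3 18 (not isolated)
Conditions: 17 (1.5 equiv), THF, 50 °C, slow addition of 12, argon; then air, CH2Cl2, daylight, rt
Reagents that add atoms: none
Why: Heating dissociates a CO ligand from 17, after which the alkyne binds to chromium and inserts into the metal–carbene bond, its CH end joining the former carbene carbon (new C5'–C6' bond); migratory insertion of a second CO then gives a chromium-bound dienylketene (new C1'–C2' bond), which cyclises through the CH2 terminus of the alkoxyvinyl arm (new C2'–C3' bond) and tautomerises to the phenol, held as Cr(CO)3 complex 18 until air removes the metal. The closest known reaction type is the Dötz benzannulation of alkenyl(alkoxy)carbene chromium complexes with terminal alkynes. Ring B, the only ring formed, is a six-membered carbocycle assembled in a formal [3+2+1] fashion and closed by a thermal 6π electrocyclisation of the dienylketene. No stereocentre is created. The step needs regioselective insertion, which the terminal alkyne secures: its bulkier, chromone-bearing carbon avoids the carbene carbon and ends beside the CO-derived carbon, so the chromone stands at C1' ortho to the free 2'-OH, the OMe on the former carbene carbon is 5'-OMe and the tert-butoxy oxygen is O-4'. Chemoselectivity for the phenol over cyclobutenone, furan or indene-type products is favoured by the alkenyl (not aryl) carbene and the donor solvent, and slow addition should keep the electron-poor conjugated alkyne from oligomerising.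

Step 9
Reactants: 19 2-(4-tert-butoxy-2-hydroxy-5-methoxyphenyl)-5,6,7,8-tetramethoxy-4H-chromen-4-one
Product: 20 2-(2,4-dihydroxy-5-methoxyphenyl)-5,6,7,8-tetramethoxy-4H-chromen-4-one
Conditions: TFA/CH2Cl2 (1:4), 0 °C → rt
Reagents that add atoms: none
Why: Acidolysis of the aryl tert-butyl ether by E1 loss of isobutene should free 4'-OH while the five methyl ethers and the chromone stay untouched, ring B being deactivated towards C-tert-butylation by the protonated chromone.

**Compound list**

1 | 1,2,3,4-tetramethoxybenzene | COc1ccc(OC)c(OC)c1OC | starting material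
2 | N,N-dimethyl-1-(2,3,4,5-tetramethoxyphenyl)methaniminium chloride (not isolated) | C[N+](C)=Cc1cc(OC)c(OC)c(OC)c1OC.[Cl-] | intermediate
3 | 2,3,4,5-tetramethoxybenzaldehyde | O=Cc1cc(OC)c(OC)c(OC)c1OC | intermediate
4 | 2,3,4,5-tetramethoxyphenyl formate (not isolated) | O=COc1cc(OC)c(OC)c(OC)c1OC | intermediate
5 | 2,3,4,5-tetramethoxyphenol | Oc1cc(OC)c(OC)c(OC)c1OC | intermediate
6 | difluoroboron chelate of 7, BF2 bridging the phenolate oxygen and the ketone oxygen (not isolated) | CC1=[O+][B-](F)(F)Oc2c(OC)c(OC)c(OC)c(OC)c21 | intermediate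
7 | 1-(2-hydroxy-3,4,5,6-tetramethoxyphenyl)ethan-1-one | CC(=O)c1c(O)c(OC)c(OC)c(OC)c1OC | intermediate
8 | ethyl 2,2-diethoxyacetate | CCOC(OCC)C(=O)OCC | starting material
9 | 4,4-diethoxy-1-(2-hydroxy-3,4,5,6-tetramethoxyphenyl)butane-1,3-dione (not isolated) | CCOC(OCC)C(=O)CC(=O)c1c(O)c(OC)c(OC)c(OC)c1OC | intermediate
10 | 2-(diethoxymethyl)-5,6,7,8-tetramethoxy-4H-chromen-4-one | CCOC(OCC)c1cc(=O)c2c(OC)c(OC)c(OC)c(OC)c2o1 | intermediate
11 | 5,6,7,8-tetramethoxy-4-oxo-4H-chromene-2-carbaldehyde | O=Cc1cc(=O)c2c(OC)c(OC)c(OC)c(OC)c2o1 | intermediate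
12 | 2-ethynyl-5,6,7,8-tetramethoxy-4H-chromen-4-one | C#Cc1cc(=O)c2c(OC)c(OC)c(OC)c(OC)c2o1 | intermediate
13 | tert-butyl vinyl ether | C=COC(C)(C)C | starting material
14 | chromium hexacarbonyl, Cr(CO)6 | O=C=[Cr](=C=O)(=C=O)(=C=O)(=C=O)=C=O | starting material
15 | 1-tert-butoxyvinyllithium (not isolated) | [Li]C(=C)OC(C)(C)C | intermediate
16 | lithium pentacarbonyl[(1-tert-butoxyvinyl)(oxido)methylidene]chromate, the acyl chromate (not isolated) | [Li+].[O-]C(=[Cr](=C=O)(=C=O)(=C=O)(=C=O)=C=O)C(=C)OC(C)(C)C | intermediate
17 | pentacarbonyl[(1-tert-butoxyvinyl)(methoxy)carbene]chromium | COC(=[Cr](=C=O)(=C=O)(=C=O)(=C=O)=C=O)C(=C)OC(C)(C)C | intermediate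
18 | tricarbonylchromium complex of 19, Cr(CO)3 bound η6 to ring B, written as arene plus metal fragment (not isolated) | COc1cc(-c2cc(=O)c3c(OC)c(OC)c(OC)c(OC)c3o2)c(O)cc1OC(C)(C)C.O=C=[Cr](=C=O)=C=O | intermediate
19 | 2-(4-tert-butoxy-2-hydroxy-5-methoxyphenyl)-5,6,7,8-tetramethoxy-4H-chromen-4-one | COc1cc(-c2cc(=O)c3c(OC)c(OC)c(OC)c(OC)c3o2)c(O)cc1OC(C)(C)C | intermediate
20 | 2-(2,4-dihydroxy-5-methoxyphenyl)-5,6,7,8-tetramethoxy-4H-chromen-4-one (no stereocentres) | COc1cc(-c2cc(=O)c3c(OC)c(OC)c(OC)c(OC)c3o2)c(O)cc1O | target

**Step count**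

Total steps: 9. Longest linear sequence: 8 (steps 1 to 6, then 8 and 9); the carbene complex is a one-step side branch (step 7).

**Steps most likely to fail**

Step 8 (benzannulation). Insertion of the conjugated, electron-poor alkyne may be slow enough for thermal decay of 17 or alkyne oligomerisation to take over, and the vinylketene may be diverted into cyclobutenone or furan products instead of electrocyclising. The fallback sets out from 7 and comes back to the route at 20. Purchasable 2,4-dihydroxy-5-methoxybenzaldehyde would be benzylated twice (BnBr, K2CO3, DMF) to 2,4-bis(benzyloxy)-5-methoxybenzaldehyde F1. Claisen–Schmidt condensation of F1 with 7 (KOH, EtOH, rt) should give (E)-3-[2,4-bis(benzyloxy)-5-methoxyphenyl]-1-(2-hydroxy-3,4,5,6-tetramethoxyphenyl)prop-2-en-1-one F2. Oxidative cyclisation with I2 (cat.) in DMSO at 120 °C should close ring C to 2-[2,4-bis(benzyloxy)-5-methoxyphenyl]-5,6,7,8-tetramethoxy-4H-chromen-4-one F3. Hydrogenolysis (H2 at 1 atm, Pd/C, EtOAc, rt) would remove both benzyl groups and deliver 20.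

Step 6 (aldehyde to alkyne). The lithiated diazo reagent may attack the chromone at C-2 or at the C-4 carbonyl in competition with the aldehyde, residual aldehyde hydrate may quench it, and surplus diazo reagent may add as a dipole to the activated alkyne once it forms. The fallback sets out from 7 and comes back to the route at 12, building the alkyne into the chromone instead of homologating an aldehyde. Esterification of 7 with 3-(triisopropylsilyl)propiolic acid (EDC·HCl, DMAP, CH2Cl2) should give 2-acetyl-3,4,5,6-tetramethoxyphenyl 3-(triisopropylsilyl)prop-2-ynoate F4. LiN(SiMe3)2 in THF at −78 °C would trigger a Baker–Venkataraman O→C acyl shift to 1-(2-hydroxy-3,4,5,6-tetramethoxyphenyl)-5-(triisopropylsilyl)pent-4-yne-1,3-dione F5. H2SO4 (cat.) in AcOH should cyclodehydrate this to 5,6,7,8-tetramethoxy-2-[(triisopropylsilyl)ethynyl]-4H-chromen-4-one F6, the bulky silyl group shielding the alkyne from attack by the enol oxygen. Bu4NF buffered with AcOH in THF at 0 °C would remove the silyl group and give 12.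

Step 4 (Claisen condensation and cyclisation). C-acylation of the ketone enolate, which is flanked by two ortho substituents, may stay incomplete while O-acylation or retro-Claisen cleavage takes over, or the acetal may be lost during cyclodehydration. The fallback sets out from 7 and comes back to the route at 11, bringing the C-2 carbon in as a methyl group and oxidising it afterwards. Condensation of 7 with ethyl acetate (NaH, THF, reflux) should give 1-(2-hydroxy-3,4,5,6-tetramethoxyphenyl)butane-1,3-dione F7. HCl in AcOH would cyclise it to 5,6,7,8-tetramethoxy-2-methyl-4H-chromen-4-one F8. Riley oxidation of the activated 2-methyl group with SeO2 in refluxing dioxane should then give 11.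

Further compounds
F1 | step 8 | 2,4-bis(benzyloxy)-5-methoxybenzaldehyde | COc1cc(C=O)c(OCc2ccccc2)cc1OCc1ccccc1
F2 | step 8 | (E)-3-[2,4-bis(benzyloxy)-5-methoxyphenyl]-1-(2-hydroxy-3,4,5,6-tetramethoxyphenyl)prop-2-en-1-one | COc1cc(/C=C/C(=O)c2c(O)c(OC)c(OC)c(OC)c2OC)c(OCc2ccccc2)cc1OCc1ccccc1
F3 | step 8 | 2-[2,4-bis(benzyloxy)-5-methoxyphenyl]-5,6,7,8-tetramethoxy-4H-chromen-4-one | COc1cc(-c2cc(=O)c3c(OC)c(OC)c(OC)c(OC)c3o2)c(OCc2ccccc2)cc1OCc1ccccc1
F4 | step 6 | 2-acetyl-3,4,5,6-tetramethoxyphenyl 3-(triisopropylsilyl)prop-2-ynoate | CC(=O)c1c(OC(=O)C#C[Si](C(C)C)(C(C)C)C(C)C)c(OC)c(OC)c(OC)c1OC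
F5 | step 6 | 1-(2-hydroxy-3,4,5,6-tetramethoxyphenyl)-5-(triisopropylsilyl)pent-4-yne-1,3-dione | CC(C)[Si](C#CC(=O)CC(=O)c1c(O)c(OC)c(OC)c(OC)c1OC)(C(C)C)C(C)C
F6 | step 6 | 5,6,7,8-tetramethoxy-2-[(triisopropylsilyl)ethynyl]-4H-chromen-4-one | CC(C)[Si](C#Cc1cc(=O)c2c(OC)c(OC)c(OC)c(OC)c2o1)(C(C)C)C(C)C
F7 | step 4 | 1-(2-hydroxy-3,4,5,6-tetramethoxyphenyl)butane-1,3-dione | CC(=O)CC(=O)c1c(O)c(OC)c(OC)c(OC)c1OC
F8 | step 4 | 5,6,7,8-tetramethoxy-2-methyl-4H-chromen-4-one | Cc1cc(=O)c2c(OC)c(OC)c(OC)c(OC)c2o1
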